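The chemist at the bench and a colleague disagree about how much target this flask can ever give.

starting material 0.020 M (in portions, 3); second substrate 0.0300 M; enzyme 2.0 µM; time 2.5 min; the portions of starting material follow each other after 25 s, the first at the start

    2 ternary complex → spent catalyst (k1 = 12000 L mol⁻¹ s⁻¹)
    ternary complex → enzyme + target (k2 = 260 s⁻¹)
    starting material + enzyme ⇌ starting complex (K3 = 150 L mol⁻¹, k3 = 2.9 × 10⁶ L mol⁻¹ s⁻¹)
    second substrate + starting complex ⇌ ternary complex (K4 = 7.6 L mol⁻¹, k4 = 5.2 × 10⁵ L mol⁻¹ s⁻¹)

- percentages count the starting material that a species holds: one spent catalyst counts as two
- where a step has two of a species, its rate is k times that concentration squared, and two are used at each turn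
- run time (flask): 2.5 min

- share of the starting material used up at 2.5 min
- target at 2.5 min, in percent of the starting material charged
- amount of target if the flask were left three thousand times as long, in percent of the starting material charged

Both start from one share. Starting complex falls back at 19300 s⁻¹ and ternary complex at 68400 s⁻¹, both far faster than the 260 s⁻¹ of turnover, so the two bindings can be treated as rapid pre-equilibria. With the first portion in, the binding terms are 1.00 for starting material and 0.228 for second substrate, so ternary complex holds 10.2% of the catalyst.

The colleague argues from the clock. At that share, the first half-life of ternary complex by the loss step is 204 s, against a run of 150 s, so the colleague expects target to stall well short of the charge.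

The chemist divides one rate by the other, and I side with this reckoning. Each target made costs 1.89 × 10⁻⁵ ternary complex, and time has dropped out. Multiplying by the charge and dividing by the catalyst charge cancels the enzyme amount and gives the toll, the share of the catalyst that becomes spent catalyst while the whole charge turns to target at this fixed share: 18.9%. That is less than one whole catalyst charge, so target should reach the end of the charge. At constant share, turnover gives me 39.9% of the charge by 2.5 min.

The forecast takes the chemist's side with 41.3% used up, 41.2% target and >99.9% in the long run, holding that “only about 10% of the enzyme dies even by the end of the reaction”. That loss figure differs from my toll of 18.9%, and its conversion differs from my 39.9%.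

The simulation gives 41.1% used up, 41.1% target and >99.9% in the long run, so the chemist's view holds. At 2.50 min, this flask shows 8.07% of its catalyst spent for 41.1% target, a reading of 19.6% per whole charge's worth of target, beside the toll of 18.9%. At 25.0 min this flask held 13.1% as spent catalyst and 99.9% target, so its loss over the charge came out less than the toll. The colleague's view belongs to a toll near one whole catalyst charge, and this flask's lies below that. The neighbouring flask with 0.0075 M of second substrate, 0.375 equiv to starting material, has a binding term of 0.0570, a starting share of 2.77% and a toll of 5.12% per whole charge's worth of target, a rate ratio and not a yield that its second substrate could supply. At 2.50 min that neighbouring flask held 0.695% of its catalyst as spent catalyst, with target at 12.1%, a reading of 5.74% per whole charge's worth of target.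

All constants were set for the occasion; the rest is arithmetic.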